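The earlier runs and the new flask come from a simulation on assumed constants; the scatter is artificial.

The noon run holds 1.4 equiv of reagent and the dusk run 0.90 equiv, on the same capture agent, yet after 40.0 h their starting material stands at 27.6% and 27.2%.

| flask | starting material | reagent | capture agent | free catalyst | remark | time |
|---|---|---|---|---|---|---|
| dusk | 20 mM | 0.90 equiv | 0.40 mM | 0.1 mol% | run made earlier |  |
| noon | 20 mM | 1.4 equiv | 0.40 mM | 0.1 mol% | run made earlier |  |
| dawn | 20 mM | 1.8 equiv | 0.20 mM | 0.1 mol% | run made earlier |  |
| flask | 20 mM | 1.80 equiv | 0.400 mM | 0.1 mol% |  | 2.5 d |
- dusk (time / h: starting material / %, product / %): 3.00: 81.9, 0.7; 5.00: 74.1, 2.8; 10.0: 59.4, 3.9; 20.0: 42.1, 4.5; 40.0: 27.2, 4.2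
- noon (time / h: starting material / %, product / %): 8.00: 63.9, 3.4; 15.0: 48.6, 4.7; 20.0: 42.4, 4.2; 30.0: 34.3, 4.6; 40.0: 27.6, 5.0
- dawn (time / h: starting material / %, product / %): 3.00: 82.2, 2.4; 10.0: 57.9, 4.7; 15.0: 48.2, 6.2; 25.0: 36.1, 7.2; 40.0: 25.7, 8.2

(readings scatter by 0.5 percentage points)
- in percentages every species weighs as the starting material in it: one homo dimer counts as two
- for released group the idle adduct is counted in
- the earlier runs were read with a standard deviation of 0.5 percentage points
- steps thought possible: catalyst intermediate A <-> catalyst intermediate B; capture agent + catalyst intermediate E -> trapped intermediate; reagent + released group <-> idle adduct; starting material + free catalyst -> catalyst intermediate A; catalyst intermediate C -> released group + catalyst intermediate D; catalyst intermediate D <-> catalyst intermediate E; reagent + catalyst intermediate B -> catalyst intermediate C; catalyst intermediate E -> free catalyst + product; 2 starting material -> homo dimer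
- the earlier runs do not show how much of reagent is bound; that part of a forecast is a guess
- part of the starting material that has reacted at 2.5 d
- share of the unused reagent that is free and not bound as idle adduct, at 2.5 d

So I look to the concentration of starting material itself. In the dusk run at that time, product stands at 4.2% of the charge against 72.8% of the charge lost, so I test a second-order loss to homo dimer. Under that loss, the reciprocal of the fraction remaining climbs in a straight line. Its climb per hour is the reciprocal slope s, 0.0669 /h from the last dusk reading, and it scales with the starting concentration. The noon run gives 0.0656 /h. The flask has the dusk charge of starting material, so I reckon 19.9% left after 2.5 d, and the part reacted, c, is 80.1%.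

But the runs do not show binding. The last noon product reading, 5.0%, is 1.00 mM of product at the capture agent level of the flask, and I take as much released group for the flask. If all of that is bound, I reckon a free share of 97.1% in the flask.

The forecast gives 80% and 98%, the second above my reckoning, holding that “Loss is therefore almost entirely second-order homodimerisation”.

The flask gives 79.7% and 97.8%.

    catalyst intermediate A ⇌ catalyst intermediate B (K = 1.20, k = 0.0110 /s)
    capture agent + catalyst intermediate E → trapped intermediate (k = 0.510 /M/s)
    reagent + released group ⇌ idle adduct, settled at all times (K = 120 /M)
    starting material + free catalyst → catalyst intermediate A (k = 0.620 /M/s)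
    catalyst intermediate C → released group + catalyst intermediate D (k = 0.00670 /s)
    catalyst intermediate D ⇌ catalyst intermediate E (K = 6.30, k = 0.0390 /s)
    reagent + catalyst intermediate B → catalyst intermediate C (k = 9.90 /M/s)
    catalyst intermediate E → free catalyst + product (k = 0.00930 /s)
    2 starting material → homo dimer (k = 4.40 × 10⁻⁴ /M/s)

In the flask at 0.421 d, starting material goes to homo dimer 15 times as fast as it goes to catalyst intermediate A. At 2.50 d the flask holds 74.9% as homo dimer against 4.67% as product. At 1.25 d, s gives 33.3% left in the flask, and it holds 33.3%. For a neighbour charged with 34 mM of starting material, on the same equivalents of reagent and the same loading of free catalyst, I scale s to 0.114 /h, which gives c of 87.2%, and that neighbour reaches 86.9%.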